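## Retrosynthetic overview

1. The target comes from oxidation of a C9 carbinol that is formed by a Nozaki–Hiyama–Kishi closure of the ten-membered ring (C9–C10) between a (Z)-alkenyl iodide and an α-angeloyloxy aldehyde.
2. The α-methylene-γ-lactone is closed before the carbocycle by TEMPO oxidative lactonisation of a 2-methylene-1,4-diol (C12-OH onto C6-OH); the angelate is then put on O8 by Yamaguchi esterification.
3. C6 is set by a 1,3-anti hydroxyl-directed reduction of a (Z)-enone; the enone comes from addition of a (Z)-alkenyllithium (Normant carbocupration of propyne) to a C6 aldehyde, and the (Z)-C1=C10 iodide from a Stork–Zhao olefination.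
4. C7 is set by chelation-controlled isopropenyl Grignard addition to protected L-erythrulose; the C12 oxygen is introduced by SeO2 allylic oxidation.
5. C8, the first stereocentre, is set by a transketolase-catalysed ketol transfer from lithium hydroxypyruvate to glycolaldehyde. Ring order: lactone ring first (step 19), ten-membered ring last (step 25).

Assumption: locants C1–C15 in names are the germacranolide positions of the target (lactone O on C6, OH on C7, angelate on C8, ketone C9, exocyclic C11=C13, lactone carbonyl C12); glycolaldehyde is charged as its commercial dimer.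

## Route

Step 1
Reactants: 1 lithium hydroxypyruvate; 2 glycolaldehyde
Product: 3 L-erythrulose
Conditions: transketolase (E. coli, clarified lysate), ThDP, MgCl2, H2O, pH 7.0 (pH-stat, 1 M HCl), 25 °C
Reagents that add atoms: none
Why: Transketolase, a thiamine-diphosphate-dependent transferase, moves the glycolyl unit of hydroxypyruvate onto one face of glycolaldehyde in an enzymatic ketol transfer made irreversible by loss of CO2, which sets the (3S) carbinol (later C8) in high ee.

Step 2
Reactants: 3 L-erythrulose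
Product: 4 3,4-O-isopropylidene-L-erythrulose
Conditions: Me2C(OMe)2, acetone, TsOH (cat.), rt
Reagents that add atoms: 2,2-dimethoxypropane, COC(C)(C)OC
Why: Acid-catalysed transacetalisation closes the five-membered dioxolane on the 3,4-diol and leaves the primary hydroxyl next to the ketone free.

Step 3
Reactants: 4 3,4-O-isopropylidene-L-erythrulose
Product: 5 1-O-TBS-3,4-O-isopropylidene-L-erythrulose
Conditions: TBSCl, imidazole, DMF, 0 °C
Reagents that add atoms: tert-butyldimethylsilyl chloride, CC(C)(C)[Si](C)(C)Cl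
Why: Silylation of the only free hydroxyl gives a bulky, non-coordinating ether on the future O6.

Step 4
Reactants: 5 1-O-TBS-3,4-O-isopropylidene-L-erythrulose
Product: 6 tertiary carbinol (7R,8S) carrying the isopropenyl group
Conditions: MgBr2·OEt2, CH2Cl2, −78 °C; then CH2=C(CH3)MgBr (THF), −78 °C; aq. NH4Cl
Reagents that add atoms: isopropenylmagnesium bromide, CC(=C)[Mg]Br
Why: In this Cram-chelate (α-chelation) controlled Grignard addition magnesium bridges the ketone oxygen and the dioxolane O8 while the silyl ether stays uncoordinated, so the nucleophile enters from the face of the C8–H and gives the (7R) carbinol with O7 and O8 anti.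

Step 5
Reactants: 6 tertiary carbinol (7R,8S)
Product: 7 C6,C7-bis-TBS ether (7R,8S)
Conditions: TBSOTf, 2,6-lutidine, CH2Cl2, 0 °C → rt
Reagents that add atoms: tert-butyldimethylsilyl triflate, CC(C)(C)[Si](C)(C)OS(=O)(=O)C(F)(F)F
Why: Silyl triflate silylation caps the hindered tertiary hydroxyl, which later blocks α-ketol rearrangement of the aldehyde and keeps O7 out of the directed reduction.

Step 6
Reactants: 7 C6,C7-bis-TBS ether (7R,8S)
Product: 9 C12 allylic alcohol (7R,8S), via enal 8 (not isolated)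
Conditions: SeO2 (0.5 equiv), t-BuOOH, CH2Cl2, rt; then NaBH4, MeOH, 0 °C
Reagents that add atoms: selenium dioxide, O=[Se]=O; tert-butyl hydroperoxide, CC(C)(C)OO
Why: The Riley allylic oxidation (ene reaction then 2,3-shift) can only attack the single allylic methyl of the 1,1-disubstituted alkene, and borohydride returns any over-oxidised enal to the alcohol.

Step 7
Reactants: 9 C12 allylic alcohol (7R,8S)
Product: 10 C12 TBDPS ether (7R,8S)
Conditions: TBDPSCl, imidazole, CH2Cl2, rt
Reagents that add atoms: tert-butyldiphenylsilyl chloride, CC(C)(C)[Si](Cl)(c1ccccc1)c1ccccc1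
Why: Standard silylation of the primary allylic alcohol with a group that outlasts the later HF·pyridine steps.

Step 8
Reactants: 10 C12 TBDPS ether (7R,8S)
Product: 11 C6 primary alcohol (7R,8S)
Conditions: HF·pyridine, pyridine, THF, 0 °C → rt
Reagents that add atoms: none
Why: Buffered HF·pyridine desilylation removes the primary TBS ether much faster than the tertiary TBS or the TBDPS ether and does not touch the acetonide.

Step 9
Reactants: 11 C6 primary alcohol (7R,8S)
Product: 12 C6 aldehyde (7S,8S)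
Conditions: Dess–Martin periodinane, NaHCO3, CH2Cl2, rt
Reagents that add atoms: none
Why: Dess–Martin oxidation gives an aldehyde that has no α-hydrogen, so the quaternary C7 cannot epimerise.

Step 10
Reactants: 13 (3-bromopropoxy)(tert-butyl)dimethylsilane; 14 propyne
Product: 18 (Z)-tert-butyl[(5-iodo-4-methylpent-4-en-1-yl)oxy]dimethylsilane, via alkylmagnesium bromide 15 (not isolated), via alkylcopper 16 (not isolated), via alkenylcopper 17 (not isolated)
Conditions: Mg, Et2O; CuBr·SMe2, Et2O/Me2S, −45 °C; propyne, −25 °C; I2, THF, −50 → 0 °C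
Reagents that add atoms: iodine, II
Why: Normant carbocupration adds the alkyl group and copper syn across propyne (alkyl to the methyl-bearing carbon) and iodinolysis proceeds with retention, which fixes the (Z)-C4=C5 geometry.

Step 11
Reactants: 18 (Z)-alkenyl iodide; 12 C6 aldehyde (7S,8S)
Product: 20 C6-epimeric allylic alcohols (6RS,7R,8S), via alkenyllithium 19 (not isolated)
Conditions: 18, t-BuLi (2.1 equiv), Et2O, −78 °C; then 12, −78 °C; aq. NH4Cl at −78 °C
Reagents that add atoms: none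
Why: Iodine–lithium exchange keeps the alkene geometry and 1,2-addition to the non-enolisable aldehyde forms the C5–C6 bond; C6 forms as an epimer mixture that is erased in step 13 and reset in step 16.

Step 12
Reactants: 20 C6-epimeric allylic alcohols (6RS,7R,8S)
Product: 21 C1,C6-diol (6RS,7R,8S)
Conditions: HF·pyridine, pyridine, THF, 0 °C
Reagents that add atoms: none
Why: Selective desilylation frees the primary C1 hydroxyl while the tertiary TBS and the TBDPS ethers stay on.

Step 13
Reactants: 21 C1,C6-diol (6RS,7R,8S)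
Product: 22 keto aldehyde (7S,8S)
Conditions: Dess–Martin periodinane (3 equiv), NaHCO3, CH2Cl2, rt
Reagents that add atoms: none
Why: A double Dess–Martin oxidation gives the C1 aldehyde and the (Z)-enone at C6 in one operation under buffered, non-isomerising conditions.

Step 14
Reactants: 22 keto aldehyde (7S,8S)
Product: 23 (Z)-iodoalkene enone (7S,8S)
Conditions: [Ph3PCH2CH3]I, n-BuLi, THF, rt; I2, −78 °C; NaN(SiMe3)2, −20 °C; then 22, −78 °C
Reagents that add atoms: ethyltriphenylphosphonium iodide, CC[P+](c1ccccc1)(c1ccccc1)c1ccccc1.[I-]; iodine, II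
Why: The Stork–Zhao–Wittig olefination with the α-iodo ylide reacts with the aldehyde and not the hindered ketone and gives the (Z)-2-iodo-2-alkene (iodine cis to the chain), which is the C1=C10 geometry of the target.

Step 15
Reactants: 23 (Z)-iodoalkene enone (7S,8S)
Product: 24 8,9-diol enone (7S,8S)
Conditions: AcOH/THF/H2O (3:1:1), 40 °C
Reagents that add atoms: none
Why: Mild acetal hydrolysis frees the C8 hydroxyl needed as the directing group while the silyl ethers and the alkenyl iodide stay intact.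

Step 16
Reactants: 24 8,9-diol enone (7S,8S)
Product: 25 6,8,9-triol (6S,7R,8S)
Conditions: Me4NBH(OAc)3, MeCN/AcOH (1:1), −30 °C
Reagents that add atoms: none
Why: In this Evans–Saksena hydroxyl-directed reduction the C8 hydroxyl binds boron and delivers hydride to the ketone through a chair transition state, which gives the 1,3-anti diol and thus the (6S) carbinol.

Step 17
Reactants: 25 6,8,9-triol (6S,7R,8S)
Product: 26 8,9-acetonide C6 alcohol (6S,7R,8S)
Conditions: Me2C(OMe)2, PPTS (cat.), CH2Cl2, 0 °C → rt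
Reagents that add atoms: 2,2-dimethoxypropane, COC(C)(C)OC
Why: Acetonide formation selects the terminal 1,2-diol because the alternative six-membered acetal of the anti-1,3-diol is strained, so only O6 stays free.

Step 18
Reactants: 26 8,9-acetonide C6 alcohol (6S,7R,8S)
Product: 27 6,7,12-triol (6S,7R,8S)
Conditions: Bu4NF, THF, 0 °C → rt; aq. NH4Cl
Reagents that add atoms: none
Why: Fluoride desilylation removes the TBDPS ether and, helped by silyl migration to the neighbouring alkoxides, the hindered tertiary TBS ether.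

Step 19
Reactants: 27 6,7,12-triol (6S,7R,8S)
Product: 30 α-methylene lactone acetonide (6S,7R,8S), via enal 28 (not isolated), via lactol 29 (not isolated)
Conditions: TEMPO (cat.), PhI(OAc)2, CH2Cl2, rt
Reagents that add atoms: none
Why: TEMPO oxidative lactonisation oxidises only the primary allylic alcohol, the enal is trapped by the C6 hydroxyl as a five-membered lactol and this is oxidised on to the lactone, while O8 is blocked by the acetonide.

Step 20
Reactants: 30 α-methylene lactone acetonide (6S,7R,8S)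
Product: 31 lactone 7,8,9-triol (6S,7S,8S)
Conditions: AcOH/H2O (4:1), 40 °C
Reagents that add atoms: none
Why: Acidic acetal hydrolysis frees the 8,9-diol without opening or moving the lactone.

Step 21
Reactants: 31 lactone 7,8,9-triol (6S,7S,8S)
Product: 32 9-O-TES ether (6S,7S,8S)
Conditions: Et3SiCl, imidazole, CH2Cl2, −40 °C
Reagents that add atoms: triethylsilyl chloride, CC[Si](Cl)(CC)CC
Why: Silylation at low temperature picks the primary hydroxyl over the hindered secondary and the tertiary ones.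

Step 22
Reactants: 32 9-O-TES ether (6S,7S,8S)
Product: 33 8-O-angelate (6S,7R,8S)
Conditions: angelic acid, 2,4,6-Cl3C6H2COCl, Et3N, toluene, rt; then 32, 80 °C
Reagents that add atoms: angelic acid, C/C=C(/C)C(=O)O
Why: Yamaguchi esterification through the mixed anhydride, run without DMAP, acylates the only reactive (secondary) hydroxyl and keeps the angelate from isomerising to the tiglate.

Step 23
Reactants: 33 8-O-angelate (6S,7R,8S)
Product: 34 C9 primary alcohol (6S,7R,8S)
Conditions: HF·pyridine, pyridine, THF, 0 °C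
Reagents that add atoms: none
Why: Desilylation under mildly acidic fluoride conditions removes the primary TES ether without O8-to-O9 acyl migration.

Step 24
Reactants: 34 C9 primary alcohol (6S,7R,8S)
Product: 35 C9 aldehyde (6S,7R,8R)
Conditions: Dess–Martin periodinane, NaHCO3, CH2Cl2, 0 °C
Reagents that add atoms: none
Why: Buffered Dess–Martin oxidation gives the α-acyloxy aldehyde without epimerising C8; it is used at once.

Step 25
Reactants: 35 C9 aldehyde (6S,7R,8R)
Product: 37 macrocyclic C9 alcohols (6S,7R,8S,9RS), via alkenylchromium dichloride 36 (not isolated)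
Conditions: CrCl2 (10 equiv), NiCl2 (cat.), DMSO/THF, 2 mM, rt
Reagents that add atoms: none
Why: The intramolecular Nozaki–Hiyama–Kishi reaction adds the alkenylchromium species to the aldehyde with retention of the (Z) geometry and tolerates the lactone, the ester and the free tertiary hydroxyl; the C9 epimers converge in step 26.

Step 26
Reactants: 37 macrocyclic C9 alcohols (6S,7R,8S,9RS)
Product: 38 target CNP0276177.1 (6S,7R,8R)
Conditions: Dess–Martin periodinane, NaHCO3, CH2Cl2, 0 °C → rt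
Reagents that add atoms: none
Why: Dess–Martin oxidation of the allylic carbinol gives the (Z)-enone under near-neutral conditions that avoid retro-aldol cleavage of the β-hydroxy ketone and acyl migration.

## Compound list

1 | lithium hydroxypyruvate (lithium 3-hydroxy-2-oxopropanoate) | [Li+].[O-]C(=O)C(=O)CO | starting material
2 | glycolaldehyde (2-hydroxyacetaldehyde) | OCC=O | starting material
3 | L-erythrulose, (3S)-1,3,4-trihydroxybutan-2-one | OC[C@H](O)C(=O)CO | intermediate
4 | 3,4-O-isopropylidene-L-erythrulose, 2-hydroxy-1-[(4S)-2,2-dimethyl-1,3-dioxolan-4-yl]ethan-1-one | CC1(C)OC[C@H](O1)C(=O)CO | intermediate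
5 | 1-O-TBS-3,4-O-isopropylidene-L-erythrulose | CC1(C)OC[C@H](O1)C(=O)CO[Si](C)(C)C(C)(C)C | intermediate
6 | (2R)-1-[(tert-butyldimethylsilyl)oxy]-2-[(4S)-2,2-dimethyl-1,3-dioxolan-4-yl]-3-methylbut-3-en-2-ol (7R,8S) | CC1(C)OC[C@H](O1)[C@@](C(C)=C)(CO[Si](C)(C)C(C)(C)C)O | intermediate
7 | (2R)-1,2-bis[(tert-butyldimethylsilyl)oxy]-2-[(4S)-2,2-dimethyl-1,3-dioxolan-4-yl]-3-methylbut-3-ene (7R,8S) | CC1(C)OC[C@H](O1)[C@@](C(C)=C)(CO[Si](C)(C)C(C)(C)C)O[Si](C)(C)C(C)(C)C | intermediate
8 | 2-[(1R)-1,2-bis(TBS-oxy)-1-[(4S)-2,2-dimethyl-1,3-dioxolan-4-yl]ethyl]prop-2-enal (7R,8S) | CC1(C)OC[C@H](O1)[C@@](C(C=O)=C)(CO[Si](C)(C)C(C)(C)C)O[Si](C)(C)C(C)(C)C | intermediate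
9 | 2-[(1R)-1,2-bis(TBS-oxy)-1-[(4S)-2,2-dimethyl-1,3-dioxolan-4-yl]ethyl]prop-2-en-1-ol (7R,8S) | CC1(C)OC[C@H](O1)[C@@](C(CO)=C)(CO[Si](C)(C)C(C)(C)C)O[Si](C)(C)C(C)(C)C | intermediate
10 | C12 tert-butyldiphenylsilyl ether of 9 (7R,8S) | CC1(C)OC[C@H](O1)[C@@](C(CO[Si](c2ccccc2)(c2ccccc2)C(C)(C)C)=C)(CO[Si](C)(C)C(C)(C)C)O[Si](C)(C)C(C)(C)C | intermediate
11 | (2R)-2-(TBS-oxy)-3-[(TBDPS-oxy)methyl]-2-[(4S)-2,2-dimethyl-1,3-dioxolan-4-yl]but-3-en-1-ol (7R,8S) | CC1(C)OC[C@H](O1)[C@@](C(CO[Si](c2ccccc2)(c2ccccc2)C(C)(C)C)=C)(CO)O[Si](C)(C)C(C)(C)C | intermediate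
12 | (2S)-2-(TBS-oxy)-3-[(TBDPS-oxy)methyl]-2-[(4S)-2,2-dimethyl-1,3-dioxolan-4-yl]but-3-enal (7S,8S) | CC1(C)OC[C@H](O1)[C@@](C(CO[Si](c2ccccc2)(c2ccccc2)C(C)(C)C)=C)(C=O)O[Si](C)(C)C(C)(C)C | intermediate
13 | (3-bromopropoxy)(tert-butyl)dimethylsilane | BrCCCO[Si](C)(C)C(C)(C)C | starting material
14 | propyne | CC#C | starting material
15 | [3-(tert-butyldimethylsilyloxy)propyl]magnesium bromide | Br[Mg]CCCO[Si](C)(C)C(C)(C)C | intermediate
16 | [3-(tert-butyldimethylsilyloxy)propyl]copper (MgBr2 complex) | [Cu]CCCO[Si](C)(C)C(C)(C)C | intermediate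
17 | (Z)-[5-(tert-butyldimethylsilyloxy)-2-methylpent-1-en-1-yl]copper | [Cu]/C=C(/C)CCCO[Si](C)(C)C(C)(C)C | intermediate
18 | (Z)-tert-butyl[(5-iodo-4-methylpent-4-en-1-yl)oxy]dimethylsilane | I/C=C(/C)CCCO[Si](C)(C)C(C)(C)C | intermediate
19 | (Z)-[5-(tert-butyldimethylsilyloxy)-2-methylpent-1-en-1-yl]lithium | [Li]/C=C(/C)CCCO[Si](C)(C)C(C)(C)C | intermediate
20 | C6-epimeric allylic alcohols (6RS,7R,8S): (4Z)-alkene, C1-OTBS, C7-OTBS, C12-OTBDPS, 8,9-O-isopropylidene | CC1(C)OC[C@H](O1)[C@@](C(CO[Si](c2ccccc2)(c2ccccc2)C(C)(C)C)=C)(C(O)/C=C(/C)CCCO[Si](C)(C)C(C)(C)C)O[Si](C)(C)C(C)(C)C | intermediate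
21 | C1,C6-diol (6RS,7R,8S): (4Z)-alkene, C7-OTBS, C12-OTBDPS, 8,9-O-isopropylidene | CC1(C)OC[C@H](O1)[C@@](C(CO[Si](c2ccccc2)(c2ccccc2)C(C)(C)C)=C)(C(O)/C=C(/C)CCCO)O[Si](C)(C)C(C)(C)C | intermediate
22 | keto aldehyde (7S,8S): C1 aldehyde, (4Z)-en-6-one, C7-OTBS, C12-OTBDPS, 8,9-O-isopropylidene | CC1(C)OC[C@H](O1)[C@@](C(CO[Si](c2ccccc2)(c2ccccc2)C(C)(C)C)=C)(C(=O)/C=C(/C)CCC=O)O[Si](C)(C)C(C)(C)C | intermediate
23 | (Z)-iodoalkene enone (7S,8S): (1Z)-10-iodo-1(10)-ene, (4Z)-en-6-one, C7-OTBS, C12-OTBDPS, 8,9-O-isopropylidene | CC1(C)OC[C@H](O1)[C@@](C(CO[Si](c2ccccc2)(c2ccccc2)C(C)(C)C)=C)(C(=O)/C=C(/C)CC/C=C(/C)I)O[Si](C)(C)C(C)(C)C | intermediate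
24 | 8,9-diol enone (7S,8S): as 23 with free C8-OH and C9-OH | OC[C@H](O)[C@@](C(CO[Si](c1ccccc1)(c1ccccc1)C(C)(C)C)=C)(C(=O)/C=C(/C)CC/C=C(/C)I)O[Si](C)(C)C(C)(C)C | intermediate
25 | 6,8,9-triol (6S,7R,8S): C7-OTBS, C12-OTBDPS, (1Z)-iodoalkene, (4Z)-alkene | OC[C@H](O)[C@@](C(CO[Si](c1ccccc1)(c1ccccc1)C(C)(C)C)=C)([C@@H](O)/C=C(/C)CC/C=C(/C)I)O[Si](C)(C)C(C)(C)C | intermediate
26 | 8,9-O-isopropylidene C6 alcohol (6S,7R,8S): C7-OTBS, C12-OTBDPS | CC1(C)OC[C@H](O1)[C@@](C(CO[Si](c2ccccc2)(c2ccccc2)C(C)(C)C)=C)([C@@H](O)/C=C(/C)CC/C=C(/C)I)O[Si](C)(C)C(C)(C)C | intermediate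
27 | 6,7,12-triol (6S,7R,8S): 8,9-O-isopropylidene, (1Z)-iodoalkene, (4Z)-alkene | CC1(C)OC[C@H](O1)[C@@](C(CO)=C)([C@@H](O)/C=C(/C)CC/C=C(/C)I)O | intermediate
28 | C12 enal of 27 (6S,7R,8S) | CC1(C)OC[C@H](O1)[C@@](C(C=O)=C)([C@@H](O)/C=C(/C)CC/C=C(/C)I)O | intermediate
29 | five-membered lactol (6S,7R,8S), C12 epimers | C=C1C(O)O[C@@H](/C=C(/C)CC/C=C(/C)I)[C@@]1(O)[C@@H]2COC(C)(C)O2 | intermediate
30 | α-methylene-γ-lactone (6,12-olide) with 7-OH and 8,9-O-isopropylidene (6S,7R,8S) | C=C1C(=O)O[C@@H](/C=C(/C)CC/C=C(/C)I)[C@@]1(O)[C@@H]2COC(C)(C)O2 | intermediate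
31 | lactone 7,8,9-triol (6S,7S,8S) | C=C1C(=O)O[C@@H](/C=C(/C)CC/C=C(/C)I)[C@@]1(O)[C@@H](O)CO | intermediate
32 | 9-O-triethylsilyl ether of 31 (6S,7S,8S) | C=C1C(=O)O[C@@H](/C=C(/C)CC/C=C(/C)I)[C@@]1(O)[C@@H](O)CO[Si](CC)(CC)CC | intermediate
33 | 8-O-angelate 9-O-TES ether (6S,7R,8S) | C=C1C(=O)O[C@@H](/C=C(/C)CC/C=C(/C)I)[C@@]1(O)[C@@H](OC(=O)/C(C)=C\C)CO[Si](CC)(CC)CC | intermediate
34 | 8-O-angelate C9 primary alcohol (6S,7R,8S) | C=C1C(=O)O[C@@H](/C=C(/C)CC/C=C(/C)I)[C@@]1(O)[C@@H](OC(=O)/C(C)=C\C)CO | intermediate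
35 | 8-O-angelate C9 aldehyde (6S,7R,8R) | C=C1C(=O)O[C@@H](/C=C(/C)CC/C=C(/C)I)[C@@]1(O)[C@@H](OC(=O)/C(C)=C\C)C=O | intermediate
36 | (Z)-alkenylchromium dichloride derived from 35 (6S,7R,8R) | C=C1C(=O)O[C@@H](/C=C(/C)CC/C=C(/C)[Cr](Cl)Cl)[C@@]1(O)[C@@H](OC(=O)/C(C)=C\C)C=O | intermediate
37 | (1Z,4Z)-germacradienolide C9 alcohols (6S,7R,8S,9RS): 7-OH, 8-O-angelate, 6,12-olide, 11(13)-ene | C=C1C(=O)O[C@H]2/C=C(/C)CC/C=C(/C)C(O)[C@H](OC(=O)/C(C)=C\C)[C@@]12O | intermediate
38 | CNP0276177.1 (6S,7R,8R): 8-angeloyloxy-7-hydroxy-9-oxo-(1Z,4Z)-germacra-1(10),4,11(13)-trien-6,12-olide | C=C1C(=O)O[C@H]2/C=C(/C)CC/C=C(/C)C(=O)[C@H](OC(=O)/C(C)=C\C)[C@@]12O | target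

## Step count and risks

Total step count: 26. Longest linear sequence: 25 steps (steps 1–9 and 11–26); step 10 makes the side fragment.

Three steps most likely to fail:

Step 14 (Stork–Zhao olefination). Yields are often modest, and the basic ylide may erode Z/E purity or touch the (Z)-enone. The fallback sets out from keto aldehyde 22. A Ramirez dibromo-olefination (CBr4, PPh3, Et3N, CH2Cl2, 0 °C) gives the 1,1-dibromoalkene F1. A trans-selective Negishi monomethylation (MeZnCl, Pd(t-Bu3P)2 cat., THF, 0 °C) replaces only the bromide trans to the chain and gives the (Z)-alkenyl bromide F2. A copper-catalysed halide exchange with retention of geometry (CuI cat., NaI, trans-N,N′-dimethylcyclohexane-1,2-diamine, 1,4-dioxane, 100 °C) then comes back to the route at iodide 23.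

Step 16 (directed reduction). The γ-hydroxy enone 24 can close to a hemiketal or undergo oxa-Michael addition, and the crowded C7 may lower the anti selectivity. The fallback sets out from enone 23 with the acetonide still in place and uses a catalyst-controlled Corey–Bakshi–Shibata reduction ((R)-2-methyl-CBS-oxazaborolidine, catecholborane, toluene, −78 °C). The fully substituted C7 is taken as the large group, with the antipodal catalyst as the check. This gives the (6S) alcohol directly and comes back to the route at 26, bypassing 24 and 25; it makes no compound beyond the list (F0).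

Step 25 (ten-membered ring closure). The strained (Z,Z)-cyclodecadiene may form slowly, and the chromium alkoxide next to the angelate invites acyl migration. The fallback sets out from aldehyde 35 and closes the ring at the ketone oxidation level. Pinnick oxidation (NaClO2, NaH2PO4, 2-methyl-2-butene, t-BuOH/H2O) gives the carboxylic acid F3. Mukaiyama thioesterification (2,2′-dipyridyl disulfide, PPh3, CH2Cl2) gives the S-(2-pyridyl) thioester F4. An intramolecular nickel-catalysed, zirconium-assisted reductive coupling of the alkenyl iodide with the thioester (NiBr2·dtbbpy cat., Cp2ZrCl2, Zn, DMI/EtOAc, high dilution, rt) forms the enone directly and comes back to the route at target 38, bypassing 37 and step 26.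

## Further compounds

F1 | step 14 | 1,1-dibromoalkene from 22 (7S,8S): C1 aldehyde replaced by CH=CBr2 | CC1(C)OC[C@H](O1)[C@@](C(CO[Si](c2ccccc2)(c2ccccc2)C(C)(C)C)=C)(C(=O)/C=C(/C)CCC=C(Br)Br)O[Si](C)(C)C(C)(C)C
F2 | step 14 | (Z)-alkenyl bromide analogue of 23 (7S,8S) | CC1(C)OC[C@H](O1)[C@@](C(CO[Si](c2ccccc2)(c2ccccc2)C(C)(C)C)=C)(C(=O)/C=C(/C)CC/C=C(/C)Br)O[Si](C)(C)C(C)(C)C
F0 | step 16 | none | none
F3 | step 25 | C9 carboxylic acid from 35 (6S,7R,8R) | C=C1C(=O)O[C@@H](/C=C(/C)CC/C=C(/C)I)[C@@]1(O)[C@@H](OC(=O)/C(C)=C\C)C(=O)O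
F4 | step 25 | C9 S-(2-pyridyl) thioester (6S,7R,8R) | C=C1C(=O)O[C@@H](/C=C(/C)CC/C=C(/C)I)[C@@]1(O)[C@@H](OC(=O)/C(C)=C\C)C(=O)Sc2ccccn2
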